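The route rests on disconnecting the bond between C2 of the tetrahydrofuran ring and C1 of the 1,3,4-trisubstituted phenol ring. C2 is both an acetal-type carbon next to ring oxygen O1 and a benzylic carbon para to that ring's phenol oxygen, so it is formed by Friedel–Crafts capture of a cyclic oxocarbenium ion. The ion comes from a 2-acetoxy-3,4-cis-dimethyl-5-aryl-tetrahydrofuran; the nucleophile is the fully built, benzyl-protected (R)-2-(1-arylpropan-2-yl)phenol, which reacts para to its oxygen. In one operation the two halves are joined and C2 is set trans to the C3 methyl by the cis C3/C4 methyl pair. The pseudo-meso core stems from catalytic desymmetrisation of meso-2,3-dimethylsuccinic anhydride.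

Key step: step 7

Remark: the three phenols are carried as benzyl ethers throughout; in steps 2 and 6 the ligand antipode is the one that delivers the configuration drawn (both antipodes are available), to be confirmed on the first run.

Step 1
Reactants: 1 meso-2,3-dimethylsuccinic acid
Product: 2 meso-2,3-dimethylsuccinic anhydride (cis-3,4-dimethyldihydrofuran-2,5-dione)
Conditions: AcCl (neat), reflux; evaporate
Reagents that add atoms: none
Why: Cyclodehydration of a 1,4-diacid to the five-membered anhydride through a mixed anhydride under non-basic conditions should keep the cis (meso) relationship of the two methyl groups; no stereocentre is made.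

Step 2
Reactants: 2 meso-2,3-dimethylsuccinic anhydride; 3 1-(benzyloxy)-4-bromobenzene
Product: 6 (2R,3S)-4-[4-(benzyloxy)phenyl]-2,3-dimethyl-4-oxobutanoic acid, via aryllithium 4 (not isolated), via arylzinc triflate 5 (not isolated)
Conditions: 3, n-BuLi, THF, −78 °C; Zn(OTf)2, −78 °C → rt; then 2, [Rh(cod)Cl]2 (4 mol %), t-Bu-PHOX (8 mol %), THF–DMF, 50 °C; aq. HCl work-up
Reagents that add atoms: none
Why: Rh-catalysed enantioselective desymmetrising cross-coupling of a meso cyclic anhydride with an arylzinc reagent (acyl–O oxidative addition at one enantiotopic carbonyl, transmetalation, reductive elimination) should fix the absolute configuration of both methyl-bearing carbons at once, the chiral P,N ligand choosing the carbonyl on the (S)-configured carbon.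

Step 3
Reactants: 6 (2R,3S)-4-[4-(benzyloxy)phenyl]-2,3-dimethyl-4-oxobutanoic acid
Product: 8 (3R,4S,5S)-5-[4-(benzyloxy)phenyl]-3,4-dimethyldihydrofuran-2(3H)-one, via hydroxy acid 7 (not isolated)
Conditions: L-Selectride (2.2 equiv), THF, −78 → −20 °C; 2 M HCl, rt; then TsOH (cat.), CH2Cl2, rt
Reagents that add atoms: none
Why: Felkin–Anh reduction of the α-branched aryl ketone by a bulky hydride should give the anti (4S) carbinol, which lactonises under acid to the 3,4-cis-4,5-trans lactone; this is also the more stable C5 epimer, so any acid-mediated equilibration at the p-alkoxybenzylic carbon converges on it.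

Step 4
Reactants: 8 (3R,4S,5S)-5-[4-(benzyloxy)phenyl]-3,4-dimethyldihydrofuran-2(3H)-one
Product: 10 (3R,4S,5S)-5-[4-(benzyloxy)phenyl]-3,4-dimethyltetrahydrofuran-2-yl acetate (both anomers), via aluminium lactolate 9 (not isolated)
Conditions: DIBAL-H (1.1 equiv), CH2Cl2, −78 °C; then pyridine, DMAP, Ac2O, −78 → 0 °C
Reagents that add atoms: acetic anhydride CC(=O)OC(C)=O
Why: One-flask reductive acetylation of a lactone, in which the tetrahedral aluminium hemiacetal is acylated before it collapses, should give the lactol acetate without touching C3; the anomeric mixture is irrelevant because C2 is planarised in step 7.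

Step 5
Reactants: 11 1-(benzyloxy)-2-ethynylbenzene; 12 1-(benzyloxy)-4-iodobenzene
Product: 14 (E)-1-(benzyloxy)-2-{1-[4-(benzyloxy)phenyl]prop-1-en-2-yl}benzene, via alkenylalane 13 (not isolated)
Conditions: 11, Me3Al (2 equiv), Cp2ZrCl2 (20 mol %), CH2Cl2, 0 °C → rt; then 12, Pd(PPh3)4 (3 mol %), ZnCl2 (cat.), THF, rt
Reagents that add atoms: trimethylaluminium C[Al](C)C
Why: Negishi zirconium-catalysed syn-carboalumination of the terminal aryl alkyne (methyl to the aryl-bearing carbon, aluminium to the terminus) followed by Pd-catalysed cross-coupling with retention should give the trisubstituted alkene as the single E isomer.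

Step 6
Reactants: 14 (E)-1-(benzyloxy)-2-{1-[4-(benzyloxy)phenyl]prop-1-en-2-yl}benzene
Product: 15 (R)-1-(benzyloxy)-2-{1-[4-(benzyloxy)phenyl]propan-2-yl}benzene
Conditions: H2 (50 bar), [Ir(cod){(S)-t-Bu-PHOX}]BArF (1 mol %), CH2Cl2, rt
Reagents that add atoms: none
Why: Iridium–P,N-catalysed asymmetric hydrogenation of an unfunctionalised (E)-1,2-diarylpropene should set the benzylic (R) centre by catalyst-controlled face selection on the geometrically pure alkene, and cationic iridium catalysts do not hydrogenolyse benzyl ethers.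

Step 7
Reactants: 10 (3R,4S,5S)-5-[4-(benzyloxy)phenyl]-3,4-dimethyltetrahydrofuran-2-yl acetate; 15 (R)-1-(benzyloxy)-2-{1-[4-(benzyloxy)phenyl]propan-2-yl}benzene
Product: 17 (2R,3R,4S,5S)-2-{4-(benzyloxy)-3-[(2R)-1-(4-(benzyloxy)phenyl)propan-2-yl]phenyl}-5-[4-(benzyloxy)phenyl]-3,4-dimethyltetrahydrofuran, via oxocarbenium ion 16 (not isolated)
Conditions: 10, 15 (1.3 equiv), BF3·OEt2 (promoter), CH2Cl2, −78 → −30 °C
Reagents that add atoms: none
Why: BF3 ionises the anomeric acetate of 10 to the cyclic oxocarbenium ion 16 (O1=C2), which is attacked by the carbon para to the benzyloxy group on the sec-alkyl-bearing ring of 15; loss of a proton restores the arene and acetic acid is released. The closest known reaction type is the Lewis-acid Friedel–Crafts C-arylation of five-membered lactol acetates or methyl acetals by alkoxyarenes, as used for C-aryl furanosides and 2,5-diaryl-3,4-dimethyltetrahydrofurans. No ring is closed. The new stereocentre C2 is set by substrate control: in the envelope with the C4 methyl pseudo-equatorial the arene enters from the inside face, anti to the C3 and C4 methyl groups, giving 2,3-trans and 2,5-cis, which is also the more stable isomer should the p-alkoxybenzylic C2–O bond re-ionise. The step needs site selectivity for that para carbon over the ortho position of the same ring and over the ortho positions of the two 4-substituted benzyloxyphenyl rings; it is the only free position para to an oxygen in either partner, and a bulky secondary cation strongly disfavours ortho attack. Low temperature keeps the benzylic C5–O bond of the ring from ionising.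

Step 8
Reactants: 17 (2R,3R,4S,5S)-2-{4-(benzyloxy)-3-[(2R)-1-(4-(benzyloxy)phenyl)propan-2-yl]phenyl}-5-[4-(benzyloxy)phenyl]-3,4-dimethyltetrahydrofuran
Product: 18 (2R,3R,4S,5S)-2-{4-hydroxy-3-[(2R)-1-(4-hydroxyphenyl)propan-2-yl]phenyl}-5-(4-hydroxyphenyl)-3,4-dimethyltetrahydrofuran (target)
Conditions: H2 (1 atm), 10% Pd/C, EtOAc–MeOH, rt
Reagents that add atoms: none
Why: Hydrogenolysis of the three aryl benzyl ethers under neutral conditions at 1 atm should be much faster than cleavage of the ring benzylic C–O bonds of the tetrahydrofuran, and no stereocentre is touched.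

Compound list
1 | meso-2,3-dimethylsuccinic acid | C[C@@H](C(=O)O)[C@H](C)C(=O)O | starting material
2 | meso-2,3-dimethylsuccinic anhydride | C[C@@H]1[C@H](C)C(=O)OC1=O | intermediate
3 | 1-(benzyloxy)-4-bromobenzene | Brc1ccc(OCc2ccccc2)cc1 | starting material
4 | [4-(benzyloxy)phenyl]lithium | [Li]c1ccc(OCc2ccccc2)cc1 | intermediate
5 | [4-(benzyloxy)phenyl]zinc triflate | FC(F)(F)S(=O)(=O)O[Zn]c1ccc(OCc2ccccc2)cc1 | intermediate
6 | (2R,3S)-4-[4-(benzyloxy)phenyl]-2,3-dimethyl-4-oxobutanoic acid | C[C@@H](C(=O)O)[C@H](C)C(=O)c1ccc(OCc2ccccc2)cc1 | intermediate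
7 | (2R,3S,4S)-4-[4-(benzyloxy)phenyl]-4-hydroxy-2,3-dimethylbutanoic acid | C[C@@H](C(=O)O)[C@H](C)[C@@H](c1ccc(OCc2ccccc2)cc1)O | intermediate
8 | (3R,4S,5S)-5-[4-(benzyloxy)phenyl]-3,4-dimethyldihydrofuran-2(3H)-one (3,4-cis, 4,5-trans) | C[C@@H]1[C@H](C)[C@@H](c2ccc(OCc3ccccc3)cc2)OC1=O | intermediate
9 | diisobutylaluminium lactolate of 8 | C[C@@H]1[C@H](C)[C@@H](c2ccc(OCc3ccccc3)cc2)OC1O[Al](CC(C)C)CC(C)C | intermediate
10 | (3R,4S,5S)-5-[4-(benzyloxy)phenyl]-3,4-dimethyltetrahydrofuran-2-yl acetate (both anomers) | C[C@@H]1[C@H](C)[C@@H](c2ccc(OCc3ccccc3)cc2)OC1OC(C)=O | intermediate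
11 | 1-(benzyloxy)-2-ethynylbenzene | C#Cc1ccccc1OCc1ccccc1 | starting material
12 | 1-(benzyloxy)-4-iodobenzene | Ic1ccc(OCc2ccccc2)cc1 | starting material
13 | (E)-{2-[2-(benzyloxy)phenyl]prop-1-en-1-yl}dimethylalane | C[Al](C)/C=C(\C)c1ccccc1OCc1ccccc1 | intermediate
14 | (E)-1-(benzyloxy)-2-{1-[4-(benzyloxy)phenyl]prop-1-en-2-yl}benzene | C/C(=C\c1ccc(OCc2ccccc2)cc1)c1ccccc1OCc1ccccc1 | intermediate
15 | (R)-1-(benzyloxy)-2-{1-[4-(benzyloxy)phenyl]propan-2-yl}benzene | C[C@H](Cc1ccc(OCc2ccccc2)cc1)c1ccccc1OCc1ccccc1 | intermediate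
16 | (3R,4S,5S)-5-[4-(benzyloxy)phenyl]-3,4-dimethyl-4,5-dihydro-3H-furan-1-ium (oxocarbenium ion) | C[C@@H]1[C@H](C)[C@@H](c2ccc(OCc3ccccc3)cc2)[O+]=C1 | intermediate
17 | (2R,3R,4S,5S)-2-{4-(benzyloxy)-3-[(2R)-1-(4-(benzyloxy)phenyl)propan-2-yl]phenyl}-5-[4-(benzyloxy)phenyl]-3,4-dimethyltetrahydrofuran | C[C@@H]1[C@H](C)[C@@H](c2ccc(OCc3ccccc3)cc2)O[C@H]1c1ccc(OCc2ccccc2)c([C@H](C)Cc2ccc(OCc3ccccc3)cc2)c1 | intermediate
18 | (2R,3R,4S,5S)-2-{4-hydroxy-3-[(2R)-1-(4-hydroxyphenyl)propan-2-yl]phenyl}-5-(4-hydroxyphenyl)-3,4-dimethyltetrahydrofuran (2,3-trans, 3,4-cis, 4,5-trans) | C[C@@H]1[C@H](C)[C@@H](c2ccc(O)cc2)O[C@H]1c1ccc(O)c([C@H](C)Cc2ccc(O)cc2)c1 | target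

Total step count: 8. Longest linear sequence: 6 (steps 1, 2, 3, 4, 7, 8).

Steps most likely to fail

Step 7. The arylation may lose site selectivity (competing attack through an ortho position of either alkoxyaryl ring), or the Lewis acid may erode the facial selectivity by opening the ring at the benzylic C5–O bond. The fallback fixes the site with a halogen and uses an aryl-metal nucleophile; it sets out from 15 and 10 and comes back at 17. NBS in MeCN at 0 °C should brominate 15 para to the ether oxygen of the ring bearing the sec-alkyl group to give (R)-1-(benzyloxy)-4-bromo-2-{1-[4-(benzyloxy)phenyl]propan-2-yl}benzene F1. Magnesium insertion in the presence of LiCl and ZnCl2 (THF, rt) should convert it into the arylzinc chloride F2. Acetate 10 is exchanged with benzenesulfinic acid (CaCl2, CH2Cl2, rt) to the (3R,4S,5S)-5-[4-(benzyloxy)phenyl]-3,4-dimethyl-2-(phenylsulfonyl)tetrahydrofuran F3. F2 and F3 (THF, rt) should then combine by loss of sulfinate and addition of the arylzinc to the same oxocarbenium ion, anti to the two methyl groups, to give 17; organozinc addition to 2-sulfonyl cyclic ethers is known chemistry.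

Step 6. Enantioface discrimination may be insufficient, or conversion may stall, because the ortho-benzyloxy group sits next to the trisubstituted alkene. The fallback replaces catalysis by an auxiliary-controlled alkylation; it sets out from 12 and comes back at 15. Commercial [2-(benzyloxy)phenyl]acetic acid is coupled (PivCl, Et3N; then lithiated (S)-4-benzyloxazolidin-2-one, THF, −78 °C) to the imide (S)-4-benzyl-3-{2-[2-(benzyloxy)phenyl]acetyl}oxazolidin-2-one F4. Evans alkylation (NaHMDS, MeI, THF, −78 °C), with methyl entering anti to the benzyl group of the auxiliary, should give (S)-4-benzyl-3-{(S)-2-[2-(benzyloxy)phenyl]propanoyl}oxazolidin-2-one F5. LiBH4 in THF–H2O releases the auxiliary and gives (S)-2-[2-(benzyloxy)phenyl]propan-1-ol F6, and TsCl in pyridine gives its tosylate (S)-2-[2-(benzyloxy)phenyl]propyl 4-methylbenzenesulfonate F7. Iodide 12 is converted by iodine–magnesium exchange (i-PrMgCl·LiCl, THF, 0 °C) into [4-(benzyloxy)phenyl]magnesium chloride F8. Copper-catalysed coupling of F8 with F7 (Li2CuCl4 cat., THF, 0 °C → rt) leaves the stereocentre untouched and should give 15.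

Step 2. Discrimination between the two enantiotopic carbonyl groups may be insufficient, transmetalation of the functionalised arylzinc may be slow, or the carbon alpha to the new ketone may epimerise. The fallback separates the desymmetrisation from the carbon–carbon bond formation; it sets out from 2 and comes back at 8. Cinchona-alkaloid-mediated methanolysis (quinine or quinidine as required, MeOH, toluene, −55 °C) should give the hemiester (2S,3R)-4-methoxy-2,3-dimethyl-4-oxobutanoic acid F9. Oxalyl chloride with catalytic DMF (CH2Cl2, 0 °C) gives the acid chloride methyl (2R,3S)-4-chloro-2,3-dimethyl-4-oxobutanoate F10. Pd(PPh3)4-catalysed acylation of arylzinc 5 (prepared as in step 2; THF, 0 °C) should give the keto ester methyl (2R,3S)-4-[4-(benzyloxy)phenyl]-2,3-dimethyl-4-oxobutanoate F11. L-Selectride reduction (THF, −78 °C) to the hydroxy ester methyl (2R,3S,4S)-4-[4-(benzyloxy)phenyl]-4-hydroxy-2,3-dimethylbutanoate F12, followed by acid (TsOH cat., CH2Cl2), closes lactone 8 with loss of methanol.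

Further compounds
F1 | step 7 | (R)-1-(benzyloxy)-4-bromo-2-{1-[4-(benzyloxy)phenyl]propan-2-yl}benzene | C[C@H](Cc1ccc(OCc2ccccc2)cc1)c1cc(Br)ccc1OCc1ccccc1
F2 | step 7 | {4-(benzyloxy)-3-[(R)-1-(4-(benzyloxy)phenyl)propan-2-yl]phenyl}zinc chloride | C[C@H](Cc1ccc(OCc2ccccc2)cc1)c1cc([Zn]Cl)ccc1OCc1ccccc1
F3 | step 7 | (3R,4S,5S)-5-[4-(benzyloxy)phenyl]-3,4-dimethyl-2-(phenylsulfonyl)tetrahydrofuran | C[C@@H]1[C@H](C)[C@@H](c2ccc(OCc3ccccc3)cc2)OC1S(=O)(=O)c1ccccc1
F4 | step 6 | (S)-4-benzyl-3-{2-[2-(benzyloxy)phenyl]acetyl}oxazolidin-2-one | O=C(Cc1ccccc1OCc1ccccc1)N1C(=O)OC[C@@H]1Cc1ccccc1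
F5 | step 6 | (S)-4-benzyl-3-{(S)-2-[2-(benzyloxy)phenyl]propanoyl}oxazolidin-2-one | C[C@H](C(=O)N1C(=O)OC[C@@H]1Cc1ccccc1)c1ccccc1OCc1ccccc1
F6 | step 6 | (S)-2-[2-(benzyloxy)phenyl]propan-1-ol | C[C@H](CO)c1ccccc1OCc1ccccc1
F7 | step 6 | (S)-2-[2-(benzyloxy)phenyl]propyl 4-methylbenzenesulfonate | C[C@H](COS(=O)(=O)c1ccc(C)cc1)c1ccccc1OCc1ccccc1
F8 | step 6 | [4-(benzyloxy)phenyl]magnesium chloride | Cl[Mg]c1ccc(OCc2ccccc2)cc1
F9 | step 2 | (2S,3R)-4-methoxy-2,3-dimethyl-4-oxobutanoic acid | C[C@@H](C(=O)OC)[C@H](C)C(=O)O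
F10 | step 2 | methyl (2R,3S)-4-chloro-2,3-dimethyl-4-oxobutanoate | C[C@@H](C(=O)OC)[C@H](C)C(=O)Cl
F11 | step 2 | methyl (2R,3S)-4-[4-(benzyloxy)phenyl]-2,3-dimethyl-4-oxobutanoate | C[C@@H](C(=O)OC)[C@H](C)C(=O)c1ccc(OCc2ccccc2)cc1
F12 | step 2 | methyl (2R,3S,4S)-4-[4-(benzyloxy)phenyl]-4-hydroxy-2,3-dimethylbutanoate | C[C@@H](C(=O)OC)[C@H](C)[C@@H](c1ccc(OCc2ccccc2)cc1)O
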